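At early times the midnight flask gains ring almost in step with time, 4.4% by 3.00 h, and its last reading is 10.7% at 10.0 h; ring is the one species read, at one charge.

| flask | substrate | activator | remark | time |
|---|---|---|---|---|
| midnight | 0.11 M | 1 equiv | run made earlier |  |
| west | 0.060 M | 0.330 equiv |  | 30 h |
| south-east | 0.10 M | 1.00 equiv |  | 30 h |
| north | 0.20 M | 2.00 equiv |  | 30 h |
| south-west | 0.050 M | 3.00 equiv |  | 30 h |
| north-west | 0.40 M | 1.00 equiv |  | 30 h |

- midnight (time / h: ring / %): 1.50: 2.2; 3.00: 4.4; 5.00: 6.2; 6.00: 8.0; 8.00: 8.7; 10.0: 10.7

(readings scatter by 0.5 percentage points)

- the flasks put in order of amount of ring, in percent of the substrate charged, best first, at 30 h (west / south-east / north / south-west / north-west)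
- the amount of ring, in percent of the substrate charged of the flask you put first, at 30 h
- the amount of ring, in percent of the substrate charged of the flask you put last, at 30 h



So the scale needs a zero, and the symmetric case gives one: if each meeting of substrate and activator at equal charges yields ring and nothing else, the ratio of ring to remaining substrate grows in proportion to charge times time. The last midnight reading then gives that constant, 0.109 /M/h, the ring clock, and it carries the scatter of 0.5 percentage points.

But south-west, north and west are not charged equally. South-west holds 3.00 equiv of activator, and with activator held at that charge its substrate falls on a pseudo-first-order clock with a half-life of 42.4 h, which puts its ring at 38.7% at 30 h. For north, with 2.00 equiv, the clock gives 64.8%, a higher figure than for south-west. For west, with activator at 0.330 equiv as limiting reagent, the clock gives 5.93%. This reckoning ranks north, north-west, south-west, south-east, west, but it assumes that a stronger charge merely runs faster, which one concentration cannot test.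

The forecast, near this reckoning, gives north > north-west > south-west > south-east > west, top 66% and low 6%, and names the risk of “oligomerisation at high concentration”.

The flasks give south-west > north > south-east > north-west > west, with 36.1% in south-west and 7.05% in west.

    substrate + activator → activated form (k = 0.701 /M/h)
    substrate ⇌ dormant form (K = 1.89, k = 0.0833 /h)
    activated form → ring (k = 4.17 /h)
    activator → decomposed reagent (k = 0.00354 /h)
    substrate + activated form → open dimer (k = 124 /M/h)

South-west's ring stands at 36.1% against a clock value of 38.7%, yet the clock's half-life of 42.4 h is far longer than the 6.6 h for substrate by its step to activated form alone at the charged amounts, and south-west at 30 h holds 6.0% of its substrate beside 37.7% open dimer and 20.1% dormant form. With the south-west recipe at 0.013 M of substrate, the clock reads 12.0% and that neighbour holds twice as much ring, 24.4%, with open dimer at 9.06%.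

The readings come from a simulation for substances that don't exist; the scatter is artificial.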